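**Retrosynthetic overview**

- The target is a symmetric dimer of 2-hydroxy-3-methyl-6-[2-(2-methoxyphenyl)ethyl]-1,4-benzoquinone joined C5–C5'. Both quinone rings are unmasked last from a hexamethoxybiphenyl by (NH4)2Ce(NO3)6 oxidation and hydrolysis of the two vinylogous methyl esters, after hydrogenation of a bis-stilbene.
- Feature used: in each ring the biaryl carbon C5 and the chain carbon C6 are neighbours. In ring B an iodide on C6' and the free C–H on C5' can therefore take up the styryl arm (ipso) and ring A (ortho) in one palladium/norbornene three-component coupling.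
- Ring A enters as a 2-bromobenzoate. Its ester on C6 guides the arylation and is then turned into the second arm by reduction, oxidation and Horner–Wadsworth–Emmons olefination.
- Both aryl halides come from 2,6-dimethoxytoluene: formylation, Dakin oxidation, ortho-iodination and O-methylation give the iodide; carbonylation and bromination of that iodide give the bromo ester.
- Ring order: no ring is built. The two benzene rings are bought as arenes, joined in step 7, and converted together into the quinone rings in step 12.

Key step: step 7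

Assumption: the target SMILES carries no axial descriptor and the molecule has no stereocentre, so the hindered biaryl axis is made as a racemate.
Assumption: diethyl (2-methoxybenzyl)phosphonate (14) is taken as a catalogue reagent; otherwise it is one Arbuzov step from 2-methoxybenzyl chloride and P(OEt)3.

**Route**

Step 1
Reactants: 1 2,6-dimethoxytoluene
Product: 3 2,4-dimethoxy-3-methylbenzaldehyde, via iminium salt 2 (not isolated)
Conditions: POCl3, DMF, 0 °C → 90 °C; then ice/H2O
Reagents that add atoms: N,N-dimethylformamide, CN(C)C=O (formyl carbon); water, O (carbonyl oxygen)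
Why: Vilsmeier–Haack formylation should attack the ring position ortho to one OMe and para to the other (two equivalent sites by symmetry), and aqueous work-up hydrolyses the iminium salt.

Step 2
Reactants: 3 2,4-dimethoxy-3-methylbenzaldehyde
Product: 5 2,4-dimethoxy-3-methylphenol, via aryl formate 4 (not isolated)
Conditions: mCPBA, CH2Cl2, 0 °C → rt; then K2CO3 (cat.), MeOH, rt
Reagents that add atoms: mCPBA, OOC(=O)c1cccc(Cl)c1
Why: Baeyer–Villiger (Dakin-type) oxidation, in which the electron-rich aryl group migrates in preference to hydride, followed by methanolysis of the formate.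

Step 3
Reactants: 5 2,4-dimethoxy-3-methylphenol
Product: 6 6-iodo-2,4-dimethoxy-3-methylphenol
Conditions: I2 (1.0 equiv), NaHCO3, THF/H2O, 0 °C → rt
Reagents that add atoms: iodine, II
Why: Electrophilic aromatic iodination through the phenoxide, which should direct I2 to its only free ortho position (the para position carries OMe), while the neutral dimethoxyarene site is not expected to react with unactivated I2.

Step 4
Reactants: 6 6-iodo-2,4-dimethoxy-3-methylphenol
Product: 7 1-iodo-2,3,5-trimethoxy-4-methylbenzene (ring B iodide)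
Conditions: MeI, K2CO3, DMF, rt
Reagents that add atoms: iodomethane, CI
Why: Williamson ether synthesis on an acidic ortho-iodophenol. (Part of 7 is carried into step 5 and part is kept for step 7.)

Step 5
Reactants: 7 1-iodo-2,3,5-trimethoxy-4-methylbenzene
Product: 8 methyl 2,3,5-trimethoxy-4-methylbenzoate
Conditions: Pd(OAc)2 (3 mol%), Xantphos (6 mol%), CO (1 atm), Et3N, MeOH/toluene, 70 °C
Reagents that add atoms: carbon monoxide, [C-]#[O+]; methanol, CO
Why: Palladium-catalysed alkoxycarbonylation of an aryl iodide (oxidative addition, CO insertion, methanolysis of the acylpalladium), which places the ester exactly on the former C–I carbon.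

Step 6
Reactants: 8 methyl 2,3,5-trimethoxy-4-methylbenzoate
Product: 9 methyl 2-bromo-3,5,6-trimethoxy-4-methylbenzoate (ring A bromide)
Conditions: NBS, MeCN, rt, dark
Reagents that add atoms: N-bromosuccinimide, O=C1CCC(=O)N1Br
Why: Electrophilic aromatic bromination at the single remaining ring C–H, which is ortho to one OMe and para to another, under ionic conditions that should leave the aryl methyl group alone.

Step 7
Reactants: 7 1-iodo-2,3,5-trimethoxy-4-methylbenzene (1.0 equiv); 9 methyl 2-bromo-3,5,6-trimethoxy-4-methylbenzoate (1.5 equiv); 10 2-vinylanisole (2.0 equiv)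
Product: 11 methyl 3,5,6-trimethoxy-4-methyl-2-{2,4,5-trimethoxy-3-methyl-6-[(E)-2-(2-methoxyphenyl)ethenyl]phenyl}benzoate
Conditions: Pd(OAc)2 (10 mol%), tri(2-furyl)phosphine (20 mol%), norbornene (1.0 equiv), Cs2CO3 (3 equiv), DMF, 105 °C, argon
Reagents that add atoms: none
Why: Proposed new method: the closest known reaction type is the Catellani palladium/norbornene ortho-arylation of an ortho-substituted aryl iodide by an ortho-ester aryl bromide with Heck termination, which has not been shown for a 2,6-disubstituted bromide or for a tetra-ortho-substituted biaryl. Zerovalent palladium should insert into the less hindered C–I bond of 7 before the flanked C–Br bond of 9, norbornene then inserts, and the only ortho C–H (C5') is palladated to a five-membered palladacycle of divalent palladium. The ester carbonyl of 9 should guide its oxidative addition to this palladacycle (tetravalent palladium), and because the OMe on C1' sits ortho to the norbornyl-bearing carbon, reductive elimination is expected to join aryl to aryl (C5–C5') and not aryl to norbornyl. The norbornylpalladium formed then has both ortho positions occupied, so β-carbon elimination should expel norbornene and leave palladium on C6', where syn insertion of 10 and syn β-hydride elimination give the (E)-styryl arm. No ring is closed and no stereocentre is formed; the E geometry follows from the Heck step and the new axis forms as a racemate. The step needs chemoselectivity (iodide before bromide, 9 before a second molecule of 7 at the palladacycle, arylation before Heck coupling) and site selectivity, which the single ortho C–H of 7, its ortho OMe group and the chelating ester of 9 are expected to supply.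

Step 8
Reactants: 11 biaryl ester
Product: 12 (3,5,6-trimethoxy-4-methyl-2-{2,4,5-trimethoxy-3-methyl-6-[(E)-2-(2-methoxyphenyl)ethenyl]phenyl}phenyl)methanol
Conditions: LiAlH4, THF, 0 °C → reflux; aqueous NaOH work-up
Reagents that add atoms: none
Why: Hydride reduction of an ester to the primary alcohol, for which the small, strongly nucleophilic LiAlH4 should overcome the di-ortho-substituted environment while the stilbene is untouched.

Step 9
Reactants: 12 benzylic alcohol
Product: 13 3,5,6-trimethoxy-4-methyl-2-{2,4,5-trimethoxy-3-methyl-6-[(E)-2-(2-methoxyphenyl)ethenyl]phenyl}benzaldehyde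
Conditions: Dess–Martin periodinane, CH2Cl2, rt
Reagents that add atoms: none
Why: Dess–Martin oxidation of a benzylic alcohol stops cleanly at the aldehyde and tolerates the electron-rich arenes and the alkene.

Step 10
Reactants: 13 biaryl aldehyde; 14 diethyl (2-methoxybenzyl)phosphonate
Product: 15 3,3',4,4',6,6'-hexamethoxy-2,2'-bis[(E)-2-(2-methoxyphenyl)ethenyl]-5,5'-dimethyl-1,1'-biphenyl
Conditions: KOtBu, THF, 0 °C → rt
Reagents that add atoms: none
Why: Horner–Wadsworth–Emmons olefination with a benzylic phosphonate anion should give the (E)-stilbene; the geometry is in any case erased in step 11.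

Step 11
Reactants: 15 bis-stilbene
Product: 16 3,3',4,4',6,6'-hexamethoxy-2,2'-bis[2-(2-methoxyphenyl)ethyl]-5,5'-dimethyl-1,1'-biphenyl
Conditions: H2 (3 atm), 10% Pd/C, EtOAc/EtOH, rt
Reagents that add atoms: none
Why: Heterogeneous catalytic hydrogenation should saturate both disubstituted stilbene alkenes without touching aryl ethers or the biaryl.

Step 12
Reactants: 16 hexamethoxy bis(phenethyl)biphenyl
Product: 17 4,4'-dimethoxy-2,2'-bis[2-(2-methoxyphenyl)ethyl]-5,5'-dimethyl-[1,1'-bi(cyclohexa-1,4-dien-1-yl)]-3,3',6,6'-tetrone (bis-methoxyquinone)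
Conditions: (NH4)2Ce(NO3)6 (4.5 equiv), MeCN/H2O, 0 °C
Reagents that add atoms: water, O
Why: Oxidative demethylation by tetravalent cerium, in which each 1,2,4-trimethoxyarene ring should lose its para-related OMe groups (C1 and C4) to carbonyl oxygen from water and keep the C2 OMe as a vinylogous ester, while the monomethoxy anisole arms lie at higher oxidation potential.

Step 13
Reactants: 17 bis-methoxyquinone
Product: 18 4,4'-dihydroxy-2,2'-bis[2-(2-methoxyphenyl)ethyl]-5,5'-dimethyl-[1,1'-bi(cyclohexa-1,4-dien-1-yl)]-3,3',6,6'-tetrone (target)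
Conditions: 2 M NaOH, MeOH/THF, argon, 0 °C → rt; then 1 M HCl
Reagents that add atoms: sodium hydroxide, [Na+].[OH-] (hydroxide oxygen)
Why: Vinylogous ester saponification by addition–elimination, in which hydroxide adds at C2 (β to the C4 carbonyl) and expels methoxide on a fully substituted quinone that offers no other conjugate-addition site, and acidification returns the hydroxyquinone.

**Compound list**

1 | 2,6-dimethoxytoluene | Cc1c(OC)cccc1OC | starting material
2 | N-(2,4-dimethoxy-3-methylbenzylidene)-N-methylmethanaminium chloride (iminium salt) | C[N+](C)=Cc1ccc(OC)c(C)c1OC.[Cl-] | intermediate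
3 | 2,4-dimethoxy-3-methylbenzaldehyde | O=Cc1ccc(OC)c(C)c1OC | intermediate
4 | 2,4-dimethoxy-3-methylphenyl formate | O=COc1ccc(OC)c(C)c1OC | intermediate
5 | 2,4-dimethoxy-3-methylphenol | Oc1ccc(OC)c(C)c1OC | intermediate
6 | 6-iodo-2,4-dimethoxy-3-methylphenol | Oc1c(I)cc(OC)c(C)c1OC | intermediate
7 | 1-iodo-2,3,5-trimethoxy-4-methylbenzene | Ic1cc(OC)c(C)c(OC)c1OC | intermediate
8 | methyl 2,3,5-trimethoxy-4-methylbenzoate | COC(=O)c1cc(OC)c(C)c(OC)c1OC | intermediate
9 | methyl 2-bromo-3,5,6-trimethoxy-4-methylbenzoate | COC(=O)c1c(Br)c(OC)c(C)c(OC)c1OC | intermediate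
10 | 2-vinylanisole | C=Cc1ccccc1OC | starting material
11 | methyl 3,5,6-trimethoxy-4-methyl-2-{2,4,5-trimethoxy-3-methyl-6-[(E)-2-(2-methoxyphenyl)ethenyl]phenyl}benzoate | COC(=O)c1c(-c2c(/C=C/c3ccccc3OC)c(OC)c(OC)c(C)c2OC)c(OC)c(C)c(OC)c1OC | intermediate
12 | (3,5,6-trimethoxy-4-methyl-2-{2,4,5-trimethoxy-3-methyl-6-[(E)-2-(2-methoxyphenyl)ethenyl]phenyl}phenyl)methanol | OCc1c(-c2c(/C=C/c3ccccc3OC)c(OC)c(OC)c(C)c2OC)c(OC)c(C)c(OC)c1OC | intermediate
13 | 3,5,6-trimethoxy-4-methyl-2-{2,4,5-trimethoxy-3-methyl-6-[(E)-2-(2-methoxyphenyl)ethenyl]phenyl}benzaldehyde | O=Cc1c(-c2c(/C=C/c3ccccc3OC)c(OC)c(OC)c(C)c2OC)c(OC)c(C)c(OC)c1OC | intermediate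
14 | diethyl (2-methoxybenzyl)phosphonate | CCOP(=O)(Cc1ccccc1OC)OCC | starting material
15 | 3,3',4,4',6,6'-hexamethoxy-2,2'-bis[(E)-2-(2-methoxyphenyl)ethenyl]-5,5'-dimethyl-1,1'-biphenyl | COc1ccccc1/C=C/c1c(OC)c(OC)c(C)c(OC)c1-c1c(/C=C/c2ccccc2OC)c(OC)c(OC)c(C)c1OC | intermediate
16 | 3,3',4,4',6,6'-hexamethoxy-2,2'-bis[2-(2-methoxyphenyl)ethyl]-5,5'-dimethyl-1,1'-biphenyl | COc1ccccc1CCc1c(OC)c(OC)c(C)c(OC)c1-c1c(CCc2ccccc2OC)c(OC)c(OC)c(C)c1OC | intermediate
17 | 4,4'-dimethoxy-2,2'-bis[2-(2-methoxyphenyl)ethyl]-5,5'-dimethyl-[1,1'-bi(cyclohexa-1,4-dien-1-yl)]-3,3',6,6'-tetrone | COc1ccccc1CCC1=C(C2=C(CCc3ccccc3OC)C(=O)C(OC)=C(C)C2=O)C(=O)C(C)=C(OC)C1=O | intermediate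
18 | 4,4'-dihydroxy-2,2'-bis[2-(2-methoxyphenyl)ethyl]-5,5'-dimethyl-[1,1'-bi(cyclohexa-1,4-dien-1-yl)]-3,3',6,6'-tetrone | COc1ccccc1CCC1=C(C2=C(CCc3ccccc3OC)C(=O)C(O)=C(C)C2=O)C(=O)C(C)=C(O)C1=O | target

**Step count**

Total: 13 steps. Longest linear sequence: 13 steps (1 → 3 → 5 → 6 → 7 → 8 → 9 → 11 → 12 → 13 → 15 → 16 → 17 → 18; the bromide 9 is made from the iodide 7, so there is no shorter branch).

**Steps most likely to fail**

1. Step 7 (proposed new method). Reductive elimination to a tetra-ortho-substituted axis may be too slow, or the doubly flanked bromide 9 may fail to add to the palladacycle. The cycle would then drain into self-arylation of the palladacycle by a second molecule of 7, norbornene-retaining products, or direct Heck coupling of 7 with 10.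
Fallback (known chemistry, sets out from 9, returns at 15): the symmetry of the target is used instead of the three-component coupling. Classical Ullmann homocoupling of 9 (activated Cu powder, DMF, 150 °C) is the established way to tetra-ortho-substituted diphenates from 2-halo-3-alkoxybenzoates. It should give dimethyl 3,3',4,4',6,6'-hexamethoxy-5,5'-dimethyl-[1,1'-biphenyl]-2,2'-dicarboxylate F1. LiAlH4 in THF would reduce it to [3,3',4,4',6,6'-hexamethoxy-5,5'-dimethyl-[1,1'-biphenyl]-2,2'-diyl]dimethanol F2. Dess–Martin oxidation would give 3,3',4,4',6,6'-hexamethoxy-5,5'-dimethyl-[1,1'-biphenyl]-2,2'-dicarbaldehyde F3. A double Horner–Wadsworth–Emmons reaction with 14 (KOtBu, THF) then rejoins the route at 15.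

2. Step 3. Iodine may enter at the C–H flanked by OMe (ortho and para to two OMe groups), a second iodine may be introduced, or the electron-rich para-methoxyphenoxide may be oxidised.
Fallback (sets out from 5, returns at 6): the site is fixed by directed ortho-metalation. Protection with MOMCl and iPr2NEt in CH2Cl2 would give 1,3-dimethoxy-4-(methoxymethoxy)-2-methylbenzene F4. Lithiation with n-BuLi in THF at 0 °C should go next to the chelating OMOM group in preference to the OMe-flanked site, and quenching with I2 at −78 °C would give 1-iodo-3,5-dimethoxy-2-(methoxymethoxy)-4-methylbenzene F5. Cleavage of the acetal with HCl in MeOH delivers 6.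

3. Step 12. The second ring may oxidise sluggishly once the first has become an electron-poor quinone, and forcing conditions may nitrate or oxidise the anisole arms and benzylic positions. Formation of an ortho-quinone from the C1/C2 pair would be harmless, because after step 13 the 4-hydroxy-1,2-quinone is a tautomer of the target ring.
Fallback (sets out from 16, returns at 17): the oxidation is done electrochemically without a metal oxidant. Anodic oxidation of 16 (Pt anode, KOH/MeOH, constant current, 0 °C), the known conversion of 1,4-dimethoxyarenes into quinone bisketals, should give 2,2'-bis[2-(2-methoxyphenyl)ethyl]-3,3,3',3',4,4',6,6,6',6'-decamethoxy-5,5'-dimethyl-1,1'-bi(cyclohexa-1,4-dien-1-yl) F6. Mild hydrolysis of the four ketals (1 M HCl, THF, rt) gives 17.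

**Further compounds**

F1 | step 7 | dimethyl 3,3',4,4',6,6'-hexamethoxy-5,5'-dimethyl-[1,1'-biphenyl]-2,2'-dicarboxylate | COC(=O)c1c(-c2c(C(=O)OC)c(OC)c(OC)c(C)c2OC)c(OC)c(C)c(OC)c1OC
F2 | step 7 | [3,3',4,4',6,6'-hexamethoxy-5,5'-dimethyl-[1,1'-biphenyl]-2,2'-diyl]dimethanol | OCc1c(-c2c(CO)c(OC)c(OC)c(C)c2OC)c(OC)c(C)c(OC)c1OC
F3 | step 7 | 3,3',4,4',6,6'-hexamethoxy-5,5'-dimethyl-[1,1'-biphenyl]-2,2'-dicarbaldehyde | O=Cc1c(-c2c(C=O)c(OC)c(OC)c(C)c2OC)c(OC)c(C)c(OC)c1OC
F4 | step 3 | 1,3-dimethoxy-4-(methoxymethoxy)-2-methylbenzene | COCOc1ccc(OC)c(C)c1OC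
F5 | step 3 | 1-iodo-3,5-dimethoxy-2-(methoxymethoxy)-4-methylbenzene | COCOc1c(I)cc(OC)c(C)c1OC
F6 | step 12 | 2,2'-bis[2-(2-methoxyphenyl)ethyl]-3,3,3',3',4,4',6,6,6',6'-decamethoxy-5,5'-dimethyl-1,1'-bi(cyclohexa-1,4-dien-1-yl) | COc1ccccc1CCC1=C(C2=C(CCc3ccccc3OC)C(OC)(OC)C(OC)=C(C)C2(OC)OC)C(OC)(OC)C(C)=C(OC)C1(OC)OC
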